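## Structural features

Compound 37 is a furanoheliangolide-type germacranolide. Its ten-membered carbocycle (C1–C10, ring B) is bridged by an oxygen between C3 and C10, so that C1–C2–C3–O–C10 is a 3(2H)-furanone (ring A), and it is trans-fused at C6–C7 to an α-methylene-γ-butyrolactone (ring C). Ring B holds a cross-conjugated dienone: C2=C3, which is trans with respect to ring B because it lies inside ring A, and the Z alkene C4=C5 that carries the hydroxymethyl carbon C15. Three contiguous stereocentres, C6 (R), C7 (R) and C8 (R), stand on one edge (H6/H7 trans, C7–C11 anti to C8–O). The quaternary C10 (S) is insulated from them by the C9 methylene, and a fifth centre sits in the (R)-2-methylbutanoate on O8. Fragile elements are the exocyclic methylene lactone (Michael acceptor), the O8 ester (a β-leaving group whenever C6 is a carbonyl), the epimerisable α-carbon of that ester, and C7 once it is α to an aldehyde. The real difficulty is closing the strained medium ring, effectively nine-membered along the C3–O–C10 bridge, while fixing C6 relative to C7 and leaving the dienone and the Z geometry intact. The feature exploited is that C6 is a secondary allylic carbinol attached directly to the Z alkene C4=C5: the C5–C6 bond can be made by adding a C5 alkenyl metal of fixed Z geometry to a C6 aldehyde, and ring A together with the Z alkene already turns C5 towards C6.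

## Logic of the disconnections

37 ⇒ 36. The O–Si bond at C15 is the last bond cut. The primary allylic alcohol would interfere with the enolate and acylation chemistry, so it travels as a silyl ether. Nothing is gained in skeleton, only in robustness. The forward cleavage must spare the methylene lactone and the O8 ester, which calls for buffered fluoride and not a basic one.

36 ⇒ 32 (through 33, 34, 35). The C11=C13 bond is cut. The exocyclic alkene is the most reactive site of the target and is best introduced after every nucleophilic, reductive and organometallic step. The gain is that no earlier intermediate is a Michael acceptor at C13. The demand is regioselective enolisation at C11 of the lactone in the presence of the α-hydrogen of the O8 ester.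

32 ⇒ 30 (through 31). The lactone bond O6–C12 is cut, giving a free C6 carbinol and a C12 tert-butyl ester. Ring C disappears and C6 becomes the site of the ring-forming event. The demand is that O6 is the only free hydroxyl when C12 is unmasked, so that the lactone can only close to C6.

30 ⇒ 28 (through 29). The C5–C6 bond is cut between the Z alkene carbon and the allylic carbinol. This opens ring B, removes the C6 stereocentre and leaves a chain hanging from ring A. The demand is a Z alkenyl iodide and an epimerisable, elimination-prone aldehyde in one molecule, which must be joined under neutral conditions with retention of geometry and with facial control at C6.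

28 ⇒ 27 ⇒ 26 ⇒ 24 + 25. The C6 oxidation level, the O–Si bond at O6 and the O8–acyl bond are adjusted in that order. The β-acyloxy aldehyde is created only in the last step before ring closure, and the side-chain ester is put on while O6 is blocked. The gain is that the sensitive aldehyde never meets base. The demand is clean differentiation of the primary O6 from the hindered secondary O8.

24 ⇒ 23 ⇒ 22. The O6–Si bond and then the C6–N bond to the auxiliary are cut. The gain is access to an aldol retron. The demand is a hydride that removes the imide but leaves the ring A carbonyl, the alkenyl iodide and the tert-butyl ester alone.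

22 ⇒ 16 + 20 (through 21). The C7–C8 bond is cut. The anti arrangement of C11 on C7 and O on C8 is an aldol retron, and the cut divides the molecule into a furanone aldehyde and a four-carbon C6/C7/C11/C12 unit. The demand is anti selectivity with absolute control from the auxiliary, and a C12 ester that cannot lactonise onto O8.

20 ⇒ 17 + 18 (through 19). The N–C6 acyl bond is cut, leading to two purchasable compounds. The demand is only selective activation of the free acid in the presence of the tert-butyl ester.

16 ⇒ 15 ⇒ 12 (through 14 and 13). After adjustment of the C8 oxidation level, the C2–C3 bond of ring A is cut and the ring oxygen–C3 bond is recognised as a former ester bond. Ring A reduces to an α-acyloxy methyl ketone. The demand is that the methyl ketone enolate attacks the ester carbonyl (five-membered transition state) faster than it adds to the iodoacrylate, and that the Z iodide survives base and acid.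

12 ⇒ 6 + 10 (through 11). The ester bond between O10 and C3 is cut, which makes the route convergent. The demand is acylation of a tertiary α-ketol without isomerising the Z iodide.

10 ⇒ 9 ⇒ 8 ⇒ 7. The C4–C15 and C5–I bonds are cut in one retrosynthetic operation (three-component iodo-aldol), after ester and silyl adjustments. The gain is a three-carbon alkynoate plus a one-carbon electrophile and an iodide source. The demand is the Z geometry, with iodine cis to the carbonyl carbon that becomes C3.

6 ⇒ 4 ⇒ 3 ⇒ 2 ⇒ 1 (through 5). The C1–C2 bond is cut (methyl nucleophile onto a masked C1 carboxyl), and the C8 oxidation level and the two carboxyl groups are differentiated. The gain is that C10 comes from the chiral pool with its oxygen and methyl group in place. The demand is mono-addition at C1 and no loss of the protected C8 oxygen.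

## Other disconnections considered

Alternative 1: The cut is C1–C2, between the future ketone carbon and an alkyne carbon. In the forward sense the iodoalkyne aldehyde A2 would be closed with CrCl2 and catalytic NiCl2 to the ten-membered propargylic alcohol A1. Oxidation at C1, removal of the silyl group on O10 and a 5-endo-dig oxa-Michael closure (acid or Ph3PAuNTf2) would then build ring A, and desilylation at O15 would finish.
- In its favour: the new carbinol centre is destroyed by oxidation, so no facial selectivity is required, which is better than the chosen plan. The aldehyde sits on the quaternary C10 and can neither epimerise nor eliminate, which is better than aldehyde 28. Alkynylchromium additions raise no question of alkene geometry. The methylene lactone is already present, so no late enolate chemistry is needed, which is also better.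
- Against it here: ring B must close around a linear C2≡C3 unit conjugated to the Z alkene, without the turn that ring A provides in 28. Ring A then has to be made transannularly in a strained ynone that is a second strong Michael acceptor next to the methylene lactone. A2 must carry the complete lactone and the C6–C8 triad through the assembly of a Z enyne.
- Comparison: on structure the chosen plan is better preorganised, because ring A is in place and robust before ring closure. On mechanism the two are equal, since both use the same chromium/nickel chemistry. On step economy the alternative is about equal: more operations after ring closure (oxidation, unmasking, cyclisation, desilylation), but none for methylenation.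

Alternative 2: The cuts are C2–C3 and C4–C5, with C2–C5 rejoined, which leads back to the cyclooctenone ynol ether A4. AgNTf2 would promote a stepwise [2+2] addition in which C4 of the ynol ether attacks the enone β-carbon C5 and the enolate carbon C2 closes onto C3. Conrotatory 4π opening of the fused cyclobutene at C2–C5 would then give the 15-O-silyl ether A3.
- In its favour: one step would form ring A, expand an eight- to a ten-membered ring and create both alkenes. The cis,trans diene expected from conrotatory opening of a cis-fused cyclobutene is exactly the geometry of 37 (C2=C3 trans in ring B, C4=C5 Z). C6 is set before the key step, and A3 is one step from the target. On bonds formed per step and on the post-key-step count it is better than the chosen plan.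
- Against it here: the two-atom tether C10–O forces the linear ynol ether to reach C5 across the ring through a bridged, highly strained first bond formation. An alkyl ynol ether on a tertiary carbon with β-hydrogens is prone to retro-ene loss of a ketene. The cyclooctenone with three stereocentres and the methylene lactone is itself a demanding target, and silver-promoted ynol ether/enone cycloadditions are established mainly between separate partners.
- Comparison: structurally it is the most convergent in complexity. Mechanistically it is far less secured than an alkenylchromium addition. Its step economy advantage after the key step is offset by the longer and less certain route to A4.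

Alternative 3: The cut is C7–C8. The bromomethylbutenolide aldehyde A6 would be treated with CrCl2 (divalent chromium, no nickel needed) to give an allylchromium species whose γ-carbon C7 adds to the C8 aldehyde. This would close ring B, shift the alkene to C11=C13 and give the 8-hydroxy tricycle A5. Esterification with 25 and desilylation would follow.
- In its favour: the methylene lactone appears in the key step, so the separate methylenation and the lactonisation are saved, which is better than the chosen plan on step economy. C6 is already present and should direct C7 to the trans ring fusion by attack anti to the C6 substituent, which is equal or better for the C6/C7 relationship. The aldehyde carbon has no stereocentre next to it. Allylchromium reagents are highly aldehyde-selective, equal to the chosen plan.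
- Against it here: two stereocentres (C7 and C8) are set in the ring-closing event, and C8 depends on the macrocyclic transition state and not on a reagent. In the chosen plan C7 and C8 are fixed by an auxiliary before ring closure, which is better. The γ-hydrogen at C6 of the butenolide is allylic and acidified, so the only pre-set centre of that edge is at risk. The hindered O8 must afterwards be acylated next to the methylene lactone.
- Comparison: on structure and step count this alternative is probably the shortest. On stereochemical security the chosen plan is stronger, because only one centre (C6) is left to the cyclisation, and that centre can be corrected afterwards.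

Key step: step 18

Assumption: the stereodescriptors of the key-step precursor and product were re-derived centre by centre from 37 and are consistent with it, so no configuration had to be corrected. The precursor is changed in two spectator groups only: a tert-butyl ester at C12, so that neither O8 nor O6 can lactonise before step 19, and TBDPS at O15, so that the ether survives the acid in steps 9 and 19. Compounds 1, 7, 17, 18 and 25 are taken as purchasable.

Abbreviations: germacrane numbering is used for positions. TBS = tert-butyldimethylsilyl, TBDPS = tert-butyldiphenylsilyl, TES = triethylsilyl. Fur = (2S)-5-[(1Z)-1-iodo-3-(tert-butyldiphenylsilyloxy)prop-1-en-2-yl]-2-methyl-3-oxo-2,3-dihydrofuran-2-yl.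

## Steps

Step 1
Reactants: 1 (S)-citramalic acid
Product: 2 2-[(4S)-2,2,4-trimethyl-5-oxo-1,3-dioxolan-4-yl]acetic acid
Conditions: Me2C(OMe)2, PPTS (cat.), CH2Cl2, rt
Reagents that add atoms: 2,2-dimethoxypropane COC(C)(C)OC
Why: Acid-catalysed transacetalisation; the α-hydroxy acid closes the five-membered dioxolanone in preference to a six-membered ring, which differentiates the two carboxyl groups and masks the tertiary hydroxyl without touching C10.

Step 2
Reactants: 2 2-[(4S)-2,2,4-trimethyl-5-oxo-1,3-dioxolan-4-yl]acetic acid
Product: 3 (5S)-5-(2-hydroxyethyl)-2,2,5-trimethyl-1,3-dioxolan-4-one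
Conditions: BH3·THF, THF, 0 °C to rt; MeOH quench
Reagents that add atoms: none
Why: Chemoselective borane reduction of a free carboxylic acid, which reacts through its acyloxyborane much faster than the lactone-like dioxolanone carbonyl.

Step 3
Reactants: 3 (5S)-5-(2-hydroxyethyl)-2,2,5-trimethyl-1,3-dioxolan-4-one
Product: 4 (5S)-5-[2-(tert-butyldimethylsilyloxy)ethyl]-2,2,5-trimethyl-1,3-dioxolan-4-one
Conditions: TBSCl, imidazole, CH2Cl2, 0 °C to rt
Reagents that add atoms: tert-butyldimethylsilyl chloride CC(C)(C)[Si](C)(C)Cl
Why: Standard silylation of a primary alcohol, carried out at once under neutral conditions so that the hydroxyl cannot translactonise onto the dioxolanone.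

Step 4
Reactants: 4 (5S)-5-[2-(tert-butyldimethylsilyloxy)ethyl]-2,2,5-trimethyl-1,3-dioxolan-4-one
Product: 6 (3S)-5-(tert-butyldimethylsilyloxy)-3-hydroxy-3-methylpentan-2-one, via lithium hemiketal alkoxide 5 (not isolated)
Conditions: MeLi, THF, −78 °C; AcOH, −78 °C to rt
Reagents that add atoms: methyllithium [Li]C
Why: Nucleophilic acyl addition to the dioxolanone gives the tetrahedral alkoxide 5, which is stable at −78 °C and so resists a second addition; protonation releases acetone and the α-hydroxy methyl ketone. C10 bears no hydrogen and cannot epimerise.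

Step 5
Reactants: 7 methyl propiolate
Product: 8 methyl (2Z)-2-(hydroxymethyl)-3-iodoprop-2-enoate
Conditions: MgI2, CH2O (gas from cracked paraformaldehyde), CH2Cl2, −78 to 0 °C
Reagents that add atoms: magnesium diiodide [Mg+2].[I-].[I-]; formaldehyde C=O
Why: β-Iodo Morita–Baylis–Hillman (halo-aldol) reaction: conjugate addition of iodide and aldol trapping at the α-carbon by formaldehyde occur in one operation, and the kinetic pathway places iodine cis to the ester, the Z geometry later needed at C5.

Step 6
Reactants: 8 methyl (2Z)-2-(hydroxymethyl)-3-iodoprop-2-enoate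
Product: 9 methyl (2Z)-2-[(tert-butyldiphenylsilyloxy)methyl]-3-iodoprop-2-enoate
Conditions: TBDPSCl, imidazole, CH2Cl2, 0 °C to rt
Reagents that add atoms: tert-butyldiphenylsilyl chloride CC(C)(C)[Si](Cl)(c1ccccc1)c1ccccc1
Why: Standard silylation of a primary allylic alcohol; TBDPS is chosen because it must survive the acid of steps 9 and 19.

Step 7
Reactants: 9 methyl (2Z)-2-[(tert-butyldiphenylsilyloxy)methyl]-3-iodoprop-2-enoate
Product: 10 (2Z)-2-[(tert-butyldiphenylsilyloxy)methyl]-3-iodoprop-2-enoic acid
Conditions: LiOH·H2O, THF/H2O, 0 °C to rt; 1 M HCl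
Reagents that add atoms: lithium hydroxide [Li+].[OH-]
Why: Saponification of a methyl ester; α-substituted β-iodoacrylates are poor acceptors for hydroxide at low temperature, and the TBDPS ether is stable to these conditions.

Step 8
Reactants: 10 (2Z)-2-[(tert-butyldiphenylsilyloxy)methyl]-3-iodoprop-2-enoic acid; 6 (3S)-5-(tert-butyldimethylsilyloxy)-3-hydroxy-3-methylpentan-2-one
Product: 12 (3S)-5-(tert-butyldimethylsilyloxy)-3-methyl-2-oxopentan-3-yl (2Z)-2-[(tert-butyldiphenylsilyloxy)methyl]-3-iodoprop-2-enoate, via acid chloride 11 (not isolated)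
Conditions: 1-chloro-N,N,2-trimethylprop-1-en-1-amine, CH2Cl2, 0 °C; then 6, pyridine, DMAP (cat.), 0 °C to rt
Reagents that add atoms: none
Why: Neutral acid chloride formation with the α-chloroenamine avoids the hydrogen halide that could isomerise the Z iodide; DMAP-catalysed acylation of the tertiary α-ketol follows, with C10 unaffected.

Step 9
Reactants: 12 (3S)-5-(tert-butyldimethylsilyloxy)-3-methyl-2-oxopentan-3-yl (2Z)-2-[(tert-butyldiphenylsilyloxy)methyl]-3-iodoprop-2-enoate
Product: 15 (2S)-2-(2-hydroxyethyl)-5-[(1Z)-1-iodo-3-(tert-butyldiphenylsilyloxy)prop-1-en-2-yl]-2-methylfuran-3(2H)-one, via hydroxy diketone 13 (not isolated), via furanone TBS ether 14 (not isolated)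
Conditions: LiN(SiMe3)2, THF, −78 to −20 °C; AcOH; then TsOH·H2O, MeOH, rt
Reagents that add atoms: none
Why: Intramolecular Claisen-type O-to-C acyl transfer (Baker–Venkataraman type): the kinetic methyl ketone enolate attacks the ester carbonyl through a five-membered transition state to give 13. Acid then dehydrates its cyclic hemiketal to the 3(2H)-furanone 14, and methanolysis removes the primary TBS ether while the TBDPS ether stays.

Step 10
Reactants: 15 (2S)-2-(2-hydroxyethyl)-5-[(1Z)-1-iodo-3-(tert-butyldiphenylsilyloxy)prop-1-en-2-yl]-2-methylfuran-3(2H)-one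
Product: 16 2-Fur-acetaldehyde
Conditions: Dess–Martin periodinane, NaHCO3, CH2Cl2, 0 °C to rt
Reagents that add atoms: none
Why: Dess–Martin oxidation of a primary alcohol; the buffered, non-basic medium should keep the aldehyde from β-eliminating the ring oxygen at C10.

Step 11
Reactants: 17 mono-tert-butyl succinate; 18 (4S)-4-benzyl-1,3-oxazolidin-2-one
Product: 20 tert-butyl 4-[(4S)-4-benzyl-2-oxo-1,3-oxazolidin-3-yl]-4-oxobutanoate, via mixed pivalic anhydride 19 (not isolated)
Conditions: t-BuCOCl, Et3N, THF, −20 °C; then 18, LiCl, rt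
Reagents that add atoms: none
Why: N-acylation of the oxazolidinone through a mixed anhydride; the hindered pivaloyl carbonyl directs attack to the succinyl carbonyl and the tert-butyl ester is inert.

Step 12
Reactants: 20 tert-butyl 4-[(4S)-4-benzyl-2-oxo-1,3-oxazolidin-3-yl]-4-oxobutanoate; 16 2-Fur-acetaldehyde
Product: 22 tert-butyl (3R,4R)-3-[(4S)-4-benzyl-2-oxo-1,3-oxazolidine-3-carbonyl]-4-hydroxy-5-Fur-pentanoate, via dibutylboron Z-enolate 21 (not isolated)
Conditions: Bu2BOTf, i-Pr2NEt, CH2Cl2, 0 °C; then 16·Et2AlCl (premixed), CH2Cl2, −78 °C; pH 7 buffer/MeOH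
Reagents that add atoms: none
Why: Evans aldol reaction in its Lewis-acid-mediated open-transition-state variant: the chelated Z-boron enolate 21 is attacked on the face opposite the benzyl group by the Et2AlCl-activated aldehyde, which sets C7. The antiperiplanar open transition state with the bulky aluminium-bound carbonyl favours the anti relationship, which sets C8. The remote C10 centre should have little influence, and the tert-butyl ester cannot lactonise onto O8.

Step 13
Reactants: 22 tert-butyl (3R,4R)-3-[(4S)-4-benzyl-2-oxo-1,3-oxazolidine-3-carbonyl]-4-hydroxy-5-Fur-pentanoate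
Product: 23 tert-butyl (3S,4R)-4-hydroxy-3-(hydroxymethyl)-5-Fur-pentanoate
Conditions: LiBH4, MeOH (1 equiv), THF, −10 to 0 °C
Reagents that add atoms: none
Why: Reductive cleavage of an N-acyloxazolidinone; hydride delivery within the lithium chelate of the β-hydroxy imide should be faster at low temperature than attack on the tert-butyl ester or on the vinylogous-ester carbonyl of ring A. The descriptor at C7 changes only through priorities.

Step 14
Reactants: 23 tert-butyl (3S,4R)-4-hydroxy-3-(hydroxymethyl)-5-Fur-pentanoate
Product: 24 tert-butyl (3S,4R)-4-hydroxy-3-[(triethylsilyloxy)methyl]-5-Fur-pentanoate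
Conditions: TESCl, imidazole, CH2Cl2, −20 °C
Reagents that add atoms: chlorotriethylsilane CC[Si](Cl)(CC)CC
Why: Selective silylation of the primary O6 over the hindered secondary O8, which is flanked by the C7 branch and the neopentyl-like C9.

Step 15
Reactants: 24 tert-butyl (3S,4R)-4-hydroxy-3-[(triethylsilyloxy)methyl]-5-Fur-pentanoate; 25 (R)-2-methylbutanoic acid
Product: 26 tert-butyl (3S,4R)-4-[(2R)-2-methylbutanoyloxy]-3-[(triethylsilyloxy)methyl]-5-Fur-pentanoate
Conditions: DCC, DMAP, CH2Cl2, 0 °C to rt
Reagents that add atoms: none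
Why: Steglich esterification with retention at C8; the α-centre of the simple alkanoic acid is not acidic enough to epimerise through the acylpyridinium.

Step 16
Reactants: 26 tert-butyl (3S,4R)-4-[(2R)-2-methylbutanoyloxy]-3-[(triethylsilyloxy)methyl]-5-Fur-pentanoate
Product: 27 tert-butyl (3S,4R)-3-(hydroxymethyl)-4-[(2R)-2-methylbutanoyloxy]-5-Fur-pentanoate
Conditions: HF·pyridine, pyridine, THF, 0 °C
Reagents that add atoms: none
Why: Chemoselective desilylation: a primary TES ether is cleaved far faster than the TBDPS ether, and the buffered medium is too weakly basic to move the acyl group from O8 to O6.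

Step 17
Reactants: 27 tert-butyl (3S,4R)-3-(hydroxymethyl)-4-[(2R)-2-methylbutanoyloxy]-5-Fur-pentanoate
Product: 28 tert-butyl (3R,4R)-3-formyl-4-[(2R)-2-methylbutanoyloxy]-5-Fur-pentanoate
Conditions: Dess–Martin periodinane, NaHCO3, CH2Cl2, 0 °C; used without chromatography
Reagents that add atoms: none
Why: Dess–Martin oxidation under neutral conditions, so that the β-acyloxy aldehyde neither eliminates (E1cB) nor epimerises at C7; the tert-butyl ester keeps the transient γ-hydroxy ester 27 from lactonising.

Step 18
Reactants: 28 tert-butyl (3R,4R)-3-formyl-4-[(2R)-2-methylbutanoyloxy]-5-Fur-pentanoate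
Product: 30 tert-butyl 2-[(4Z,6R,7S,8R,10S)-15-(tert-butyldiphenylsilyloxy)-6-hydroxy-8-((2R)-2-methylbutanoyloxy)-1-oxo-3,10-epoxygermacra-2,4-dien-7-yl]acetate (C11 and C12 form the acetate arm; C13 absent), via alkenylchromium dichloride 29 (not isolated)
Conditions: CrCl2 (excess), NiCl2 (cat.), degassed DMSO, rt, slow addition of 28, ca. 0.002 M
Reagents that add atoms: none
Why: CrCl2 reduces NiCl2 to zerovalent nickel, which inserts into the C5–I bond with retention; transmetalation to trivalent chromium gives 29, and the divalent nickel released is reduced again. 29 adds to the C6 aldehyde; the closest known reaction type is the Nozaki–Hiyama–Kishi macrocyclisation of alkenyl iodides onto aldehydes. Ring B closes in a 10-exo-trig mode (nine atoms if counted through the oxygen of ring A). The new stereocentre C6 is controlled by C7: in the Felkin–Anh arrangement the C8 branch is anti to the incoming C5 and the nucleophile passes the C7 hydrogen, which places O6 syn to C11 in the zigzag (6R, the configuration that lactonises trans). The anti β-acyloxy group at C8 reinforces this 1,3-anti preference. Organochromium reagents add to aldehydes but not to ketones or esters, so ring A and the three esters should survive. The Z geometry is secured by the retentive insertion and by the configurational stability of the sp2 carbon–chromium bond, and the neutral medium protects C7 and the O8 ester. Ring closure must outrun oligomerisation, which needs high dilution with slow addition and is helped by the Z alkene and the rigid ring A holding C5 near C6.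

Step 19
Reactants: 30 tert-butyl 2-[(4Z,6R,7S,8R,10S)-15-(tert-butyldiphenylsilyloxy)-6-hydroxy-8-((2R)-2-methylbutanoyloxy)-1-oxo-3,10-epoxygermacra-2,4-dien-7-yl]acetate
Product: 32 (4Z,6R,7R,8R,10S)-15-(tert-butyldiphenylsilyloxy)-8-[(2R)-2-methylbutanoyloxy]-1-oxo-3,10-epoxy-13-norgermacra-2,4-dien-12,6-olide, via hydroxy acid 31 (not isolated)
Conditions: CF3CO2H, CH2Cl2, 0 °C to rt
Reagents that add atoms: none
Why: Acidolysis of the tert-butyl ester (loss of 2-methylpropene) gives 31, which closes the γ-lactone (5-exo-trig) with the only free hydroxyl, O6. The trans ring fusion follows from the C6/C7 configuration; the TBDPS ether, the O8 ester and ring A tolerate the acid, and ionisation at C6 is disfavoured by the electron-poor diene.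

Step 20
Reactants: 32 (4Z,6R,7R,8R,10S)-15-(tert-butyldiphenylsilyloxy)-8-[(2R)-2-methylbutanoyloxy]-1-oxo-3,10-epoxy-13-norgermacra-2,4-dien-12,6-olide
Product: 36 (4Z,6R,7R,8R,10S)-15-(tert-butyldiphenylsilyloxy)-8-[(2R)-2-methylbutanoyloxy]-1-oxo-3,10-epoxygermacra-2,4,11(13)-trien-12,6-olide, via lithium lactone enolate 33 (not isolated), via Mannich base 34 (not isolated), via trimethylammonium iodide 35 (not isolated)
Conditions: LiN(SiMe3)2, THF, −78 °C; CH2=NMe2+ I−, −78 °C to rt; MeI, MeOH, rt; aq. NaHCO3, CH2Cl2, rt
Reagents that add atoms: dimethyl(methylene)ammonium iodide C=[N+](C)C.[I-]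
Why: Mannich-type α-methylenation: the amide base deprotonates the lactone CH2 at C11, which is several pKa units more acidic and far less hindered than the tertiary α-CH of the O8 ester, and the iminium salt traps 33 at −78 °C before any acyl transfer. Quaternisation and mild-base E1cB elimination then give the exocyclic alkene; ring A has no enolisable hydrogen and no stereocentre is created.

Step 21
Reactants: 36 (4Z,6R,7R,8R,10S)-15-(tert-butyldiphenylsilyloxy)-8-[(2R)-2-methylbutanoyloxy]-1-oxo-3,10-epoxygermacra-2,4,11(13)-trien-12,6-olide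
Product: 37 (4Z,6R,7R,8R,10S)-15-hydroxy-8-[(2R)-2-methylbutanoyloxy]-1-oxo-3,10-epoxygermacra-2,4,11(13)-trien-12,6-olide (CNP0307052.2)
Conditions: HF·pyridine, THF, 0 °C to rt
Reagents that add atoms: none
Why: Fluoride-mediated desilylation under weakly acidic, non-nucleophilic conditions, which should leave the methylene lactone, the O8 ester and ring A untouched.

## Compound list

1 | (S)-citramalic acid, (2S)-2-hydroxy-2-methylbutanedioic acid | OC(=O)[C@](C)(CC(=O)O)O | starting material
2 | 2-[(4S)-2,2,4-trimethyl-5-oxo-1,3-dioxolan-4-yl]acetic acid | CC1(C)OC(=O)[C@](C)(CC(=O)O)O1 | intermediate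
3 | (5S)-5-(2-hydroxyethyl)-2,2,5-trimethyl-1,3-dioxolan-4-one | CC1(C)OC(=O)[C@](C)(CCO)O1 | intermediate
4 | (5S)-5-[2-(tert-butyldimethylsilyloxy)ethyl]-2,2,5-trimethyl-1,3-dioxolan-4-one | CC1(C)OC(=O)[C@](C)(CCO[Si](C)(C)C(C)(C)C)O1 | intermediate
5 | lithium (5S)-5-[2-(tert-butyldimethylsilyloxy)ethyl]-2,2,4,5-tetramethyl-1,3-dioxolan-4-olate (hemiketal alkoxide, C4 epimers) | C[C@@]1(CCO[Si](C)(C)C(C)(C)C)OC(C)(C)OC1(C)[O-].[Li+] | intermediate
6 | (3S)-5-(tert-butyldimethylsilyloxy)-3-hydroxy-3-methylpentan-2-one | CC(=O)[C@@](C)(O)CCO[Si](C)(C)C(C)(C)C | intermediate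
7 | methyl propiolate | C#CC(=O)OC | starting material
8 | methyl (2Z)-2-(hydroxymethyl)-3-iodoprop-2-enoate | I/C=C(/CO)C(=O)OC | intermediate
9 | methyl (2Z)-2-[(tert-butyldiphenylsilyloxy)methyl]-3-iodoprop-2-enoate | I/C=C(/CO[Si](c1ccccc1)(c1ccccc1)C(C)(C)C)C(=O)OC | intermediate
10 | (2Z)-2-[(tert-butyldiphenylsilyloxy)methyl]-3-iodoprop-2-enoic acid | I/C=C(/CO[Si](c1ccccc1)(c1ccccc1)C(C)(C)C)C(=O)O | intermediate
11 | (2Z)-2-[(tert-butyldiphenylsilyloxy)methyl]-3-iodoprop-2-enoyl chloride | I/C=C(/CO[Si](c1ccccc1)(c1ccccc1)C(C)(C)C)C(=O)Cl | intermediate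
12 | (3S)-5-(tert-butyldimethylsilyloxy)-3-methyl-2-oxopentan-3-yl (2Z)-2-[(tert-butyldiphenylsilyloxy)methyl]-3-iodoprop-2-enoate | I/C=C(/CO[Si](c1ccccc1)(c1ccccc1)C(C)(C)C)C(=O)O[C@@](C)(CCO[Si](C)(C)C(C)(C)C)C(C)=O | intermediate
13 | (1Z,6S)-8-(tert-butyldimethylsilyloxy)-6-hydroxy-1-iodo-6-methyl-2-[(tert-butyldiphenylsilyloxy)methyl]oct-1-ene-3,5-dione | I/C=C(/CO[Si](c1ccccc1)(c1ccccc1)C(C)(C)C)C(=O)CC(=O)[C@@](C)(O)CCO[Si](C)(C)C(C)(C)C | intermediate
14 | (2S)-2-[2-(tert-butyldimethylsilyloxy)ethyl]-5-[(1Z)-1-iodo-3-(tert-butyldiphenylsilyloxy)prop-1-en-2-yl]-2-methylfuran-3(2H)-one | I/C=C(/CO[Si](c1ccccc1)(c1ccccc1)C(C)(C)C)C1=CC(=O)[C@](C)(CCO[Si](C)(C)C(C)(C)C)O1 | intermediate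
15 | (2S)-2-(2-hydroxyethyl)-5-[(1Z)-1-iodo-3-(tert-butyldiphenylsilyloxy)prop-1-en-2-yl]-2-methylfuran-3(2H)-one | I/C=C(/CO[Si](c1ccccc1)(c1ccccc1)C(C)(C)C)C1=CC(=O)[C@](C)(CCO)O1 | intermediate
16 | 2-Fur-acetaldehyde, 2-[(2S)-5-((1Z)-1-iodo-3-(tert-butyldiphenylsilyloxy)prop-1-en-2-yl)-2-methyl-3-oxo-2,3-dihydrofuran-2-yl]acetaldehyde | I/C=C(/CO[Si](c1ccccc1)(c1ccccc1)C(C)(C)C)C1=CC(=O)[C@](C)(CC=O)O1 | intermediate
17 | mono-tert-butyl succinate, 4-tert-butoxy-4-oxobutanoic acid | CC(C)(C)OC(=O)CCC(=O)O | starting material
18 | (4S)-4-benzyl-1,3-oxazolidin-2-one | O=C1OC[C@H](Cc2ccccc2)N1 | starting material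
19 | 4-tert-butoxy-4-oxobutanoic pivalic anhydride | CC(C)(C)OC(=O)CCC(=O)OC(=O)C(C)(C)C | intermediate
20 | tert-butyl 4-[(4S)-4-benzyl-2-oxo-1,3-oxazolidin-3-yl]-4-oxobutanoate | CC(C)(C)OC(=O)CCC(=O)N1[C@@H](Cc2ccccc2)COC1=O | intermediate
21 | dibutylboron (Z)-enolate of 20 | CC(C)(C)OC(=O)C/C=C(\OB(CCCC)CCCC)N1[C@@H](Cc2ccccc2)COC1=O | intermediate
22 | tert-butyl (3R,4R)-3-[(4S)-4-benzyl-2-oxo-1,3-oxazolidine-3-carbonyl]-4-hydroxy-5-Fur-pentanoate (7R,8R,10S) | I/C=C(/CO[Si](c1ccccc1)(c1ccccc1)C(C)(C)C)C1=CC(=O)[C@](C)(C[C@@H](O)[C@@H](CC(=O)OC(C)(C)C)C(=O)N2[C@@H](Cc3ccccc3)COC2=O)O1 | intermediate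
23 | tert-butyl (3S,4R)-4-hydroxy-3-(hydroxymethyl)-5-Fur-pentanoate | I/C=C(/CO[Si](c1ccccc1)(c1ccccc1)C(C)(C)C)C1=CC(=O)[C@](C)(C[C@@H](O)[C@@H](CC(=O)OC(C)(C)C)CO)O1 | intermediate
24 | tert-butyl (3S,4R)-4-hydroxy-3-[(triethylsilyloxy)methyl]-5-Fur-pentanoate | I/C=C(/CO[Si](c1ccccc1)(c1ccccc1)C(C)(C)C)C1=CC(=O)[C@](C)(C[C@@H](O)[C@@H](CC(=O)OC(C)(C)C)CO[Si](CC)(CC)CC)O1 | intermediate
25 | (R)-2-methylbutanoic acid | OC(=O)[C@H](C)CC | starting material
26 | tert-butyl (3S,4R)-4-[(2R)-2-methylbutanoyloxy]-3-[(triethylsilyloxy)methyl]-5-Fur-pentanoate | I/C=C(/CO[Si](c1ccccc1)(c1ccccc1)C(C)(C)C)C1=CC(=O)[C@](C)(C[C@@H](OC(=O)[C@H](C)CC)[C@@H](CC(=O)OC(C)(C)C)CO[Si](CC)(CC)CC)O1 | intermediate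
27 | tert-butyl (3S,4R)-3-(hydroxymethyl)-4-[(2R)-2-methylbutanoyloxy]-5-Fur-pentanoate | I/C=C(/CO[Si](c1ccccc1)(c1ccccc1)C(C)(C)C)C1=CC(=O)[C@](C)(C[C@@H](OC(=O)[C@H](C)CC)[C@@H](CC(=O)OC(C)(C)C)CO)O1 | intermediate
28 | tert-butyl (3R,4R)-3-formyl-4-[(2R)-2-methylbutanoyloxy]-5-Fur-pentanoate (key-step precursor) | I/C=C(/CO[Si](c1ccccc1)(c1ccccc1)C(C)(C)C)C1=CC(=O)[C@](C)(C[C@@H](OC(=O)[C@H](C)CC)[C@@H](CC(=O)OC(C)(C)C)C=O)O1 | intermediate
29 | alkenylchromium dichloride from 28 (Cl2Cr in place of iodine at C5, Z) | Cl[Cr](Cl)/C=C(/CO[Si](c1ccccc1)(c1ccccc1)C(C)(C)C)C1=CC(=O)[C@](C)(C[C@@H](OC(=O)[C@H](C)CC)[C@@H](CC(=O)OC(C)(C)C)C=O)O1 | intermediate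
30 | tert-butyl 2-[(4Z,6R,7S,8R,10S)-15-(tert-butyldiphenylsilyloxy)-6-hydroxy-8-((2R)-2-methylbutanoyloxy)-1-oxo-3,10-epoxygermacra-2,4-dien-7-yl]acetate (key-step product) | CC(C)(C)OC(=O)C[C@H]1[C@H](O)/C=C(/CO[Si](c3ccccc3)(c3ccccc3)C(C)(C)C)C2=CC(=O)[C@](C)(C[C@H]1OC(=O)[C@H](C)CC)O2 | intermediate
31 | free acid corresponding to 30 (6-hydroxy 12-oic acid) | OC(=O)C[C@H]1[C@H](O)/C=C(/CO[Si](c3ccccc3)(c3ccccc3)C(C)(C)C)C2=CC(=O)[C@](C)(C[C@H]1OC(=O)[C@H](C)CC)O2 | intermediate
32 | (4Z,6R,7R,8R,10S)-15-(tert-butyldiphenylsilyloxy)-8-[(2R)-2-methylbutanoyloxy]-1-oxo-3,10-epoxy-13-norgermacra-2,4-dien-12,6-olide | C1C(=O)O[C@@H]2/C=C(/CO[Si](c4ccccc4)(c4ccccc4)C(C)(C)C)C3=CC(=O)[C@](C)(C[C@@H](OC(=O)[C@H](C)CC)[C@@H]12)O3 | intermediate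
33 | lithium enolate of 32 (C11=C12–OLi) | C1=C([O-])O[C@@H]2/C=C(/CO[Si](c4ccccc4)(c4ccccc4)C(C)(C)C)C3=CC(=O)[C@](C)(C[C@@H](OC(=O)[C@H](C)CC)[C@@H]12)O3.[Li+] | intermediate
34 | 13-(dimethylamino)-11,13-dihydro derivative of 36 (Mannich base, C11 epimers) | CN(C)CC1C(=O)O[C@@H]2/C=C(/CO[Si](c4ccccc4)(c4ccccc4)C(C)(C)C)C3=CC(=O)[C@](C)(C[C@@H](OC(=O)[C@H](C)CC)[C@@H]12)O3 | intermediate
35 | N-methyl ammonium iodide of 34 | C[N+](C)(C)CC1C(=O)O[C@@H]2/C=C(/CO[Si](c4ccccc4)(c4ccccc4)C(C)(C)C)C3=CC(=O)[C@](C)(C[C@@H](OC(=O)[C@H](C)CC)[C@@H]12)O3.[I-] | intermediate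
36 | (4Z,6R,7R,8R,10S)-15-(tert-butyldiphenylsilyloxy)-8-[(2R)-2-methylbutanoyloxy]-1-oxo-3,10-epoxygermacra-2,4,11(13)-trien-12,6-olide | C=C1C(=O)O[C@@H]2/C=C(/CO[Si](c4ccccc4)(c4ccccc4)C(C)(C)C)C3=CC(=O)[C@](C)(C[C@@H](OC(=O)[C@H](C)CC)[C@@H]12)O3 | intermediate
37 | (4Z,6R,7R,8R,10S)-15-hydroxy-8-[(2R)-2-methylbutanoyloxy]-1-oxo-3,10-epoxygermacra-2,4,11(13)-trien-12,6-olide (CNP0307052.2) | C=C1C(=O)O[C@@H]2/C=C(/CO)C3=CC(=O)[C@](C)(C[C@@H](OC(=O)[C@H](C)CC)[C@@H]12)O3 | target

## Step count and least certain steps

Total: 21 steps. Longest linear sequence: 17 steps (steps 1–4, 8–10 and 12–21, from 1 to 37).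

Step 18 (key step). The most likely failure is insufficient facial selectivity at C6, because the conformation of the closing nine- to ten-membered ring can override the Felkin–Anh preference. Slow closure of the strained ring would in addition let intermolecular coupling and protodeiodination compete. The fallback corrects C6 after ring closure, not during it. It sets out from 28: the cyclisation product with the wrong face, the (6S)-epimer of 30 F1, would be treated with 4-nitrobenzoic acid, PPh3 and diisopropyl azodicarboxylate (Mitsunobu reaction, inversion at the allylic carbon) to give the 6-O-(4-nitrobenzoate) of 30 F2. Mild methanolysis (K2CO3, MeOH, 0 °C) of this activated ester in the presence of the hindered O8 ester returns to the route at 30.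

Step 12. The most likely failure is erosion of the anti/syn ratio, because the aldehyde is unbranched at its α-carbon and the vinylogous-ester carbonyl of ring A can sequester the aluminium Lewis acid on which the open transition state depends. The fallback replaces the Lewis-acid-mediated anti aldol by a closed-transition-state syn aldol followed by inversion at C8. It sets out from 17 and 16: 17 would be joined to (4R)-4-benzyl-1,3-oxazolidin-2-one as in step 11 to give the enantiomeric imide, tert-butyl 4-[(4R)-4-benzyl-2-oxo-1,3-oxazolidin-3-yl]-4-oxobutanoate F3. The standard Bu2BOTf/Et3N aldol with 16 (Zimmerman–Traxler chair) should give the syn adduct with C7 correct and C8 epimeric, tert-butyl (3R,4S)-3-[(4R)-4-benzyl-2-oxo-1,3-oxazolidine-3-carbonyl]-4-hydroxy-5-Fur-pentanoate F4. LiBH4 would give the 8-epi diol, tert-butyl (3S,4S)-4-hydroxy-3-(hydroxymethyl)-5-Fur-pentanoate F5, and TESCl its primary silyl ether, tert-butyl (3S,4S)-4-hydroxy-3-[(triethylsilyloxy)methyl]-5-Fur-pentanoate F6. Mitsunobu esterification of F6 with 25 (PPh3, diisopropyl azodicarboxylate) inverts C8 and returns to the route at 26.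

Step 13. The most likely failure is loss of chemoselectivity of the hydride, that is 1,2-reduction of the ring A carbonyl or conjugate reduction of the iodo dienone, since the selectivity rests only on a rate difference. The fallback brings C6 in at the aldehyde oxidation level, so that no hydride is needed. It sets out from 16: a cross-aldol catalysed by (R)-proline (DMF, 4 °C) with slowly added tert-butyl 4-oxobutanoate, an enamine aldol that is anti-selective through a hydrogen-bonded chair-like transition state, should give the β-hydroxy aldehyde, tert-butyl (3R,4R)-3-formyl-4-hydroxy-5-Fur-pentanoate F7. Esterification with 25 (DCC, DMAP, 0 °C) returns to the route at 28 and bypasses steps 12–17.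

Step 9. The most likely failure is attack of the enolate or the amide base at the iodine-bearing carbon C5 (addition–elimination) or erosion of the Z geometry, because the acyl group is itself a β-iodo acceptor under strongly basic conditions. The fallback replaces the base-mediated intramolecular acyl transfer by an intermolecular soft-enolisation C-acylation. It sets out from 6: TMSCl/imidazole would give the silyl ether, (3S)-5-(tert-butyldimethylsilyloxy)-3-methyl-3-(trimethylsilyloxy)pentan-2-one F8. MgBr2·OEt2 and i-Pr2NEt with the acid chloride 11 (magnesium enolate chelated by the α-silyloxy ketone) should then give the β-diketone, (1Z,6S)-8-(tert-butyldimethylsilyloxy)-1-iodo-6-methyl-2-[(tert-butyldiphenylsilyloxy)methyl]-6-(trimethylsilyloxy)oct-1-ene-3,5-dione F9. TsOH·H2O in MeOH removes both the trimethylsilyl and the TBS group and closes the furanone, returning to the route at 15.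

## Further compounds

F1 | step 18 | (6S)-epimer of 30, tert-butyl 2-[(4Z,6S,7S,8R,10S)-15-(tert-butyldiphenylsilyloxy)-6-hydroxy-8-((2R)-2-methylbutanoyloxy)-1-oxo-3,10-epoxygermacra-2,4-dien-7-yl]acetate | CC(C)(C)OC(=O)C[C@H]1[C@@H](O)/C=C(/CO[Si](c3ccccc3)(c3ccccc3)C(C)(C)C)C2=CC(=O)[C@](C)(C[C@H]1OC(=O)[C@H](C)CC)O2
F2 | step 18 | 6-O-(4-nitrobenzoate) of 30 | CC(C)(C)OC(=O)C[C@H]1[C@H](OC(=O)c4ccc(cc4)[N+](=O)[O-])/C=C(/CO[Si](c3ccccc3)(c3ccccc3)C(C)(C)C)C2=CC(=O)[C@](C)(C[C@H]1OC(=O)[C@H](C)CC)O2
F3 | step 12 | tert-butyl 4-[(4R)-4-benzyl-2-oxo-1,3-oxazolidin-3-yl]-4-oxobutanoate | CC(C)(C)OC(=O)CCC(=O)N1[C@H](Cc2ccccc2)COC1=O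
F4 | step 12 | tert-butyl (3R,4S)-3-[(4R)-4-benzyl-2-oxo-1,3-oxazolidine-3-carbonyl]-4-hydroxy-5-Fur-pentanoate | I/C=C(/CO[Si](c1ccccc1)(c1ccccc1)C(C)(C)C)C1=CC(=O)[C@](C)(C[C@H](O)[C@@H](CC(=O)OC(C)(C)C)C(=O)N2[C@H](Cc3ccccc3)COC2=O)O1
F5 | step 12 | tert-butyl (3S,4S)-4-hydroxy-3-(hydroxymethyl)-5-Fur-pentanoate | I/C=C(/CO[Si](c1ccccc1)(c1ccccc1)C(C)(C)C)C1=CC(=O)[C@](C)(C[C@H](O)[C@@H](CC(=O)OC(C)(C)C)CO)O1
F6 | step 12 | tert-butyl (3S,4S)-4-hydroxy-3-[(triethylsilyloxy)methyl]-5-Fur-pentanoate | I/C=C(/CO[Si](c1ccccc1)(c1ccccc1)C(C)(C)C)C1=CC(=O)[C@](C)(C[C@H](O)[C@@H](CC(=O)OC(C)(C)C)CO[Si](CC)(CC)CC)O1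
F7 | step 13 | tert-butyl (3R,4R)-3-formyl-4-hydroxy-5-Fur-pentanoate | I/C=C(/CO[Si](c1ccccc1)(c1ccccc1)C(C)(C)C)C1=CC(=O)[C@](C)(C[C@@H](O)[C@@H](CC(=O)OC(C)(C)C)C=O)O1
F8 | step 9 | (3S)-5-(tert-butyldimethylsilyloxy)-3-methyl-3-(trimethylsilyloxy)pentan-2-one | CC(=O)[C@@](C)(O[Si](C)(C)C)CCO[Si](C)(C)C(C)(C)C
F9 | step 9 | (1Z,6S)-8-(tert-butyldimethylsilyloxy)-1-iodo-6-methyl-2-[(tert-butyldiphenylsilyloxy)methyl]-6-(trimethylsilyloxy)oct-1-ene-3,5-dione | I/C=C(/CO[Si](c1ccccc1)(c1ccccc1)C(C)(C)C)C(=O)CC(=O)[C@@](C)(O[Si](C)(C)C)CCO[Si](C)(C)C(C)(C)C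
A1 | alternative 1 | ten-membered propargylic alcohol (15-O-TBS, 10-O-TES, one C1 epimer) | C=C1C(=O)O[C@@H]2/C=C(/CO[Si](C)(C)C(C)(C)C)C#C[C@@H](O)[C@](C)(C[C@@H](OC(=O)[C@H](C)CC)[C@@H]12)O[Si](CC)(CC)CC
A2 | alternative 1 | open-chain C2 iodoalkyne C1 aldehyde carrying the methylene lactone | C=C1C(=O)O[C@H](/C=C(/CO[Si](C)(C)C(C)(C)C)C#CI)[C@H]1[C@H](OC(=O)[C@H](C)CC)C[C@@](C)(C=O)O[Si](CC)(CC)CC
A3 | alternative 2 | 15-O-TBS ether of 37 | C=C1C(=O)O[C@@H]2/C=C(/CO[Si](C)(C)C(C)(C)C)C3=CC(=O)[C@](C)(C[C@@H](OC(=O)[C@H](C)CC)[C@@H]12)O3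
A4 | alternative 2 | lactone-fused cyclooctenone bearing the 3-(silyloxy)prop-1-ynyl ether on O10 | C=C1C(=O)O[C@@H]2/C=C\C(=O)[C@](C)(C[C@@H](OC(=O)[C@H](C)CC)[C@@H]12)OC#CCO[Si](C)(C)C(C)(C)C
A5 | alternative 3 | 8-hydroxy 15-O-TBS tricycle | C=C1C(=O)O[C@@H]2/C=C(/CO[Si](C)(C)C(C)(C)C)C3=CC(=O)[C@](C)(C[C@@H](O)[C@@H]12)O3
A6 | alternative 3 | 3-(bromomethyl)butenolide tethered through the Z alkene and ring A to the C8 aldehyde | BrCC1=C[C@@H](/C=C(/CO[Si](C)(C)C(C)(C)C)C2=CC(=O)[C@](C)(CC=O)O2)OC1=O
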